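Compare percentages, not molarities.

| flask | substrate | remark | time |
|---|---|---|---|
| south | 0.058 M | run made earlier |  |
| south-west | 0.30 M | run made earlier |  |
| theta | 0.050 M |  | 4.0 h |
| zeta | 0.10 M |  | 4.0 h |
| beta | 0.20 M |  | 4.0 h |

- south (time / h: product / %, substrate / %): 0.250: 5.1, 46.6; 0.833: 23.7, 8.3; 1.33: 39.3, 1.4; 2.00: 53.2, 0; 3.00: 67.9, 0.4; 4.00: 78.2, 0
- south-west (time / h: product / %, substrate / %): 0.333: 6.7, 37.3; 0.500: 11.9, 23.5; 0.833: 24.1, 7.9; 1.33: 38.4, 1.8; 2.50: 61.5, 0.2; 4.00: 79.1, 0.3

(standard deviation of a reading: 0.5 percentage points)

- [product] at the end for theta, zeta, beta, in this order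
- the course of these numbers from the first flask to the last (falls, then rises / hardly changes / rises all the way / rises, then falls / falls all the way)

- "hardly changes" means that all values lie within two and a half points (for a concentration: within two and a half percent of the largest)

Set the two runs side by side. The south-west charge is 5.17 times the south charge, yet at 0.833 h product reads 23.7% in the south run and 24.1% in the south-west run, a gap of 0.4 percentage points against a scatter of 0.5 points. Read this as first-order behaviour: the percentage curve doesn't move with the charge between these two runs.

Now take the mean of the readings at 4.00 h, 78.2% and 79.1%. That mean, 78.6%, is the end share: the part of the charged substrate that stands as product at 4.0 h. Multiply it by each charge and you get 0.0393 M for theta, 0.0786 M for zeta and 0.157 M for beta, a row that climbs with the charge. Note that theta's 0.050 M lies just below the lower of the two charges tested, 0.058 M.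

The forecast gives 0.0393 M, 0.0786 M and 0.157 M, course rises all the way, holding that “the percentage curve should not depend on concentration”.

The flasks give 0.0393 M, 0.0786 M and 0.157 M, course rises all the way.

    intermediate C → product (k = 0.0130 min⁻¹)
    intermediate A → product (k = 0.00990 min⁻¹)
    substrate → intermediate A (k = 0.0500 min⁻¹)
    intermediate B → intermediate C (k = 0.00860 min⁻¹)
    intermediate A → intermediate B (k = 0.00590 min⁻¹)

In theta at 0.231 h, substrate has a half-life of 0.23 h by its turning into intermediate A, shorter than the 1.2 h of intermediate A by its turning into product, and intermediate A is made 3.57 times faster than it is used up. At 4.00 h theta holds 0% substrate, while intermediates A, B and C stand at 3.30%, 9.86% and 8.28%, together 21.4% of the charge. On zeta's charge the end share gives 0.0786 M, and zeta holds 0.0786 M.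

Readings and results were computed for an exercise; noise was put on by code.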